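The route rests on a [4+2] disconnection of ring B at C1–C2 and C3–C4. C2 and C3, two neighbouring tertiary carbinol carbons with anti hydroxyls and anti carboxyl and hydroxymethyl carbons, amount to a dihydroxyfumarate; because O–C2 and the one-carbon arm on C3 share a face with the C1 aryl group, they can be locked in one 1,3-dioxin-4-one ring, made chiral by spiro fusion to (−)-menthone. Ring A with C1 and C4 is an o-benzylbenzaldehyde whose photoenol adds across that alkene: one operation closes ring B and sets C1, C2 and C3. The precursors are thus a diarylmethane aldehyde and a benzyl-protected spiro dioxinone; deoxygenation, hydrolysis, borane reduction and hydrogenolysis finish.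

Key step: step 10

Assumption: the diene is taken to approach the dioxinone on the face remote from the isopropyl-bearing carbon of the menthane ring; should the bias be the reverse, the other spiro epimer from step 9 would be carried through the same steps.

Step 1
Reactants: 1 vanillin
Product: 2 4-(benzyloxy)-3-methoxybenzaldehyde
Conditions: BnBr, K2CO3, DMF, 60 °C
Reagents that add atoms: benzyl bromide, BrCc1ccccc1
Why: Williamson etherification of the phenoxide masks the phenol, so that the methoxy group and not a free hydroxyl steers the bromination that follows.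

Step 2
Reactants: 2 4-(benzyloxy)-3-methoxybenzaldehyde
Product: 3 4-(benzyloxy)-2-bromo-5-methoxybenzaldehyde
Conditions: Br2, NaOAc, AcOH, rt
Reagents that add atoms: bromine, BrBr
Why: Electrophilic aromatic bromination of a 3,4-dialkoxybenzaldehyde should occur para to the methoxy group and ortho to the formyl group, which is the carbon that later carries C1.

Step 3
Reactants: 4 3,4-dihydroxy-5-methoxybenzaldehyde
Product: 5 3,4-bis(benzyloxy)-5-methoxybenzaldehyde
Conditions: BnBr, K2CO3, DMF, 60 °C
Reagents that add atoms: benzyl bromide, BrCc1ccccc1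
Why: Double Williamson etherification protects the catechol as benzyl ethers that last until the final hydrogenolysis.

Step 4
Reactants: 5 3,4-bis(benzyloxy)-5-methoxybenzaldehyde
Product: 6 [3,4-bis(benzyloxy)-5-methoxyphenyl]methanol
Conditions: NaBH4, MeOH–THF, 0 °C
Reagents that add atoms: none
Why: Borohydride reduction converts the aryl aldehyde cleanly into the benzylic alcohol and leaves the ethers alone.

Step 5
Reactants: 6 [3,4-bis(benzyloxy)-5-methoxyphenyl]methanol
Product: 7 3,4-bis(benzyloxy)-5-methoxybenzyl chloride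
Conditions: SOCl2, CH2Cl2, 0 °C to rt
Reagents that add atoms: thionyl chloride, O=S(Cl)Cl
Why: Deoxychlorination through the chlorosulfite is fast for an electron-rich benzylic alcohol and gives the halide needed for zinc insertion.

Step 6
Reactants: 7 3,4-bis(benzyloxy)-5-methoxybenzyl chloride; 3 4-(benzyloxy)-2-bromo-5-methoxybenzaldehyde
Product: 9 4-(benzyloxy)-2-[3,4-bis(benzyloxy)-5-methoxybenzyl]-5-methoxybenzaldehyde, via benzylzinc chloride 8 (not isolated)
Conditions: Zn, LiCl, THF, 25 °C; then 3, Pd(OAc)2, SPhos, THF, 40 °C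
Reagents that add atoms: none
Why: LiCl-assisted zinc insertion into the benzylic C–Cl bond followed by Negishi sp3–sp2 coupling joins the two arenes through the future C1, and the benzylzinc halide is too weak a nucleophile to add to the free aldehyde.

Step 7
Reactants: 10 tert-butyl bromoacetate
Product: 11 tert-butyl 2-(benzyloxy)acetate
Conditions: BnOH, NaH, THF, 0 °C to rt
Reagents that add atoms: benzyl alcohol, OCc1ccccc1
Why: Williamson SN2 displacement on the activated α-bromo ester is routine, and the bulky tert-butyl ester resists transesterification by the alkoxide.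

Step 8
Reactants: 11 tert-butyl 2-(benzyloxy)acetate; 12 dibenzyl oxalate
Product: 13 1-benzyl 4-tert-butyl 3-(benzyloxy)-2-oxobutanedioate (largely enolised)
Conditions: LDA, THF, −78 °C; then inverse addition to 12; aq. HCl quench
Reagents that add atoms: none
Why: Crossed Claisen condensation succeeds because the oxalate cannot enolise and is the more electrophilic ester, and the acidic product is kept as its enolate until work-up.

Step 9
Reactants: 13 1-benzyl 4-tert-butyl 3-(benzyloxy)-2-oxobutanedioate; 14 (−)-menthone
Product: 15 benzyl (2R,2′S,5′R)-5-(benzyloxy)-2′-isopropyl-5′-methyl-4-oxo-4H-spiro[1,3-dioxine-2,1′-cyclohexane]-6-carboxylate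
Conditions: TFAA, TFA, CH2Cl2, 0 °C to rt
Reagents that add atoms: none
Why: Acid anhydride mediated dioxinone formation from a tert-butyl β-keto ester and a ketone (loss of isobutene, then condensation) builds the ring under conditions that spare benzyl ethers; the spiro centre forms reversibly as a mixture, from which the (R)-configured material is separated by chromatography and the remainder re-equilibrated in the same acid.

Step 10
Reactants: 9 4-(benzyloxy)-2-[3,4-bis(benzyloxy)-5-methoxybenzyl]-5-methoxybenzaldehyde; 15 spiro dioxinone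
Product: 17 all-cis cycloadduct (tetralin numbering: 1S,2S,3S,4R; C1 aryl, C2–O, C3–C(=O) and C4–OH on one face; cis-fused spiro-menthylidene 1,3-dioxan-4-one across C2–C3), via photoenol 16 (not isolated)
Conditions: hν (365 nm), degassed toluene, rt
Reagents that add atoms: none
Why: Proposed new method: n→π* excitation of 9 is followed by 1,5-hydrogen transfer from the doubly benzylic CH2 and gives the long-lived E,E-dienol 16, an electron-rich diene that should add in a concerted, suprafacial [4+2] across C5=C6 of 15 with rearomatisation of ring A as driving force; the closest known reactions are photoenolisation/Diels–Alder trappings of o-benzylbenzaldehydes by fumarates or maleic anhydride and face-selective cycloadditions of menthone-derived spiro dioxinones, but a tetrasubstituted 5-alkoxy-6-carboalkoxy dioxinone has not served as the dienophile. Ring B closes as a six-membered carbocycle by intermolecular cycloaddition that forms C1–C2 and C3–C4 together, cis-fused to the resulting dioxanone. C2 and C3 follow from the ring-locked alkene geometry (C2–O cis to the C3 carbonyl carbon, hence the trans diol) and take their absolute configuration from the spiro centre, whose isopropyl-bearing carbon C2′ screens one face so that the diene should add on the side of the C6′ methylene. C1 is set by the E geometry of the benzylidene terminus in a ring-endo transition state (aryl cis to C2–O), and the temporary C4 carbinol (OH cis to the aryl group) by the E enol terminus. Regiochemistry should follow from pairing the more nucleophilic CHAr terminus, remote from the OH donor, with C6, the β-carbon of the planar vinylogous ester, while an OH···O=C4 hydrogen bond at the other terminus supports the same regio- and endo orientation. Room temperature keeps 15 below its cycloreversion temperature, at 365 nm only the aldehyde should absorb, and untrapped dienol simply reverts to 9.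

Step 11
Reactants: 17 all-cis cycloadduct
Product: 19 C3 carboxylic acid with C2 benzyl ester (1S,2S,3S; C2–OH free, C3–OBn, C4 H2), via C4-deoxy acylal 18 (not isolated)
Conditions: Et3SiH, TFA, CH2Cl2, −20 to 0 °C; evaporate; then 2 M HCl, THF, 40 °C
Reagents that add atoms: none
Why: Ionic hydrogenation removes the one stereocentre that is not needed, because the C4 carbinol lies para to the ring A benzyloxy group, ionises in TFA and cannot eliminate towards the quaternary C3, and aqueous acid then hydrolyses the acylal by alkyl–oxygen cleavage so that menthone leaves with the water oxygen while C1, C2, C3 and all benzyl groups stay untouched.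

Step 12
Reactants: 19 C3 carboxylic acid with C2 benzyl ester
Product: 20 pentabenzyl plicatic acid, benzyl (1S,2S,3R)-3,7-bis(benzyloxy)-1-[3,4-bis(benzyloxy)-5-methoxyphenyl]-2-hydroxy-3-(hydroxymethyl)-6-methoxy-1,2,3,4-tetrahydronaphthalene-2-carboxylate
Conditions: BH3·THF, THF, 0 °C to rt; MeOH quench
Reagents that add atoms: none
Why: Borane reduces a free carboxylic acid through its acyloxyborane much faster than an ester, so only the C3 carboxyl becomes CH2OH and no stereocentre is touched.

Step 13
Reactants: 20 pentabenzyl plicatic acid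
Product: 21 plicatic acid, (1S,2S,3R)-1-(3,4-dihydroxy-5-methoxyphenyl)-2,3,7-trihydroxy-3-(hydroxymethyl)-6-methoxy-1,2,3,4-tetrahydronaphthalene-2-carboxylic acid
Conditions: H2 (1 atm), Pd(OH)2/C, THF–MeOH, rt, air excluded on work-up
Reagents that add atoms: none
Why: Catalytic hydrogenolysis cleaves the three aryl benzyl ethers, the tertiary benzyl ether and the benzyl ester in one operation, and the core has no other benzylic C–O bond and no stereocentre that could be affected.

Compound list
1 | vanillin (4-hydroxy-3-methoxybenzaldehyde) | COc1cc(C=O)ccc1O | starting material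
2 | 4-(benzyloxy)-3-methoxybenzaldehyde | COc1cc(C=O)ccc1OCc1ccccc1 | intermediate
3 | 4-(benzyloxy)-2-bromo-5-methoxybenzaldehyde | COc1cc(C=O)c(Br)cc1OCc1ccccc1 | intermediate
4 | 3,4-dihydroxy-5-methoxybenzaldehyde | COc1cc(C=O)cc(O)c1O | starting material
5 | 3,4-bis(benzyloxy)-5-methoxybenzaldehyde | COc1cc(C=O)cc(OCc2ccccc2)c1OCc1ccccc1 | intermediate
6 | [3,4-bis(benzyloxy)-5-methoxyphenyl]methanol | COc1cc(CO)cc(OCc2ccccc2)c1OCc1ccccc1 | intermediate
7 | 3,4-bis(benzyloxy)-5-methoxybenzyl chloride | COc1cc(CCl)cc(OCc2ccccc2)c1OCc1ccccc1 | intermediate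
8 | [3,4-bis(benzyloxy)-5-methoxybenzyl]zinc chloride (LiCl complex, in THF) | COc1cc(C[Zn]Cl)cc(OCc2ccccc2)c1OCc1ccccc1 | intermediate
9 | 4-(benzyloxy)-2-[3,4-bis(benzyloxy)-5-methoxybenzyl]-5-methoxybenzaldehyde | COc1cc(C=O)c(Cc2cc(OC)c(OCc3ccccc3)c(OCc3ccccc3)c2)cc1OCc1ccccc1 | intermediate
10 | tert-butyl bromoacetate | CC(C)(C)OC(=O)CBr | starting material
11 | tert-butyl 2-(benzyloxy)acetate | CC(C)(C)OC(=O)COCc1ccccc1 | intermediate
12 | dibenzyl oxalate | O=C(OCc1ccccc1)C(=O)OCc1ccccc1 | starting material
13 | 1-benzyl 4-tert-butyl 3-(benzyloxy)-2-oxobutanedioate | O=C(OCc1ccccc1)C(=O)C(OCc1ccccc1)C(=O)OC(C)(C)C | intermediate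
14 | (−)-menthone, (2S,5R)-2-isopropyl-5-methylcyclohexanone | C[C@@H]1CC[C@@H](C(C)C)C(=O)C1 | starting material
15 | benzyl (2R,2′S,5′R)-5-(benzyloxy)-2′-isopropyl-5′-methyl-4-oxo-4H-spiro[1,3-dioxine-2,1′-cyclohexane]-6-carboxylate | O=C1O[C@@]2(C[C@H](C)CC[C@H]2C(C)C)OC(C(=O)OCc2ccccc2)=C1OCc1ccccc1 | intermediate
16 | E,E-hydroxy-o-quinodimethane from 9 (enol OH and aryl group both pointing outward) | O/C=C1\C=C(OC)C(OCc2ccccc2)=C/C1=C\c1cc(OC)c(OCc2ccccc2)c(OCc2ccccc2)c1 | intermediate
17 | all-cis cycloadduct: (1S,2S,3S,4R)-1-aryl-4-hydroxytetralin with CO2Bn and the acetal oxygen on C2, OBn and the acylal carbonyl on C3, spiro centre R | COc1cc2c(cc1OCc1ccccc1)[C@H](c1cc(OC)c(OCc3ccccc3)c(OCc3ccccc3)c1)[C@@]3(C(=O)OCc4ccccc4)[C@](OCc4ccccc4)(C(=O)O[C@@]4(C[C@H](C)CC[C@H]4C(C)C)O3)[C@@H]2O | intermediate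
18 | C4-deoxy acylal, (1S,2S,3S), spiro-menthylidene dioxanone retained | COc1cc2c(cc1OCc1ccccc1)[C@H](c1cc(OC)c(OCc3ccccc3)c(OCc3ccccc3)c1)[C@@]3(C(=O)OCc4ccccc4)[C@](OCc4ccccc4)(C(=O)O[C@@]4(C[C@H](C)CC[C@H]4C(C)C)O3)C2 | intermediate
19 | (1S,2S,3S) C3 carboxylic acid with C2 benzyl ester, C2–OH free, C3–OBn | COc1cc2c(cc1OCc1ccccc1)[C@H](c1cc(OC)c(OCc3ccccc3)c(OCc3ccccc3)c1)[C@@](O)(C(=O)OCc1ccccc1)[C@](OCc1ccccc1)(C(=O)O)C2 | intermediate
20 | pentabenzyl plicatic acid, (1S,2S,3R) | COc1cc2c(cc1OCc1ccccc1)[C@H](c1cc(OC)c(OCc3ccccc3)c(OCc3ccccc3)c1)[C@@](O)(C(=O)OCc1ccccc1)[C@](OCc1ccccc1)(CO)C2 | intermediate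
21 | plicatic acid, (1S,2S,3R) | COc1cc2c(cc1O)[C@H](c1cc(O)c(O)c(OC)c1)[C@@](O)(C(=O)O)[C@](O)(CO)C2 | target

Total step count: 13. Longest linear sequence: 8 steps (4 → 5 → 6 → 7 → 9 → 17 → 19 → 20 → 21).

Steps most likely to fail

Step 10 (bears the label). The dienol may revert to the aldehyde faster than the hindered, donor-substituted alkene traps it, or the addition may proceed with poor regio- or facial control. The fallback uses known chemistry and replaces the cycloaddition by an epoxide-opening Friedel–Crafts ring closure; it sets out from 5 and comes back at 21. Knoevenagel condensation of 5 with benzyl 4-[4-(benzyloxy)-3-methoxyphenyl]-3-oxobutanoate F1 (from bought [4-(benzyloxy)-3-methoxyphenyl]acetic acid by magnesium malonate chain extension) would give the arylidene β-keto ester benzyl 2-{[3,4-bis(benzyloxy)-5-methoxyphenyl]methylidene}-4-[4-(benzyloxy)-3-methoxyphenyl]-3-oxobutanoate F2. Enantio- and diastereoselective nucleophilic (Weitz–Scheffer) epoxidation with a TADDOL-derived hydroperoxide and base should give the (2S,3S)-glycidic keto ester F3, in which the aryl group is cis to the keto group. BF3·OEt2 in CH2Cl2 at −78 °C should then trigger 6-endo attack of the vanillyl ring, para to its methoxy group, on the benzylic epoxide carbon with inversion; this forms C1–C8a and gives the (1S,2S)-2-hydroxy-3-tetralone F4 with the aryl group cis to C2–OH. Non-basic methylenation of the C3 ketone (Zn, CH2Br2, TiCl4) would give the exocyclic alkene F5, and OsO4/NMO, adding anti to the allylic C2 oxygen and the C1 aryl group, the triol benzyl ester F6 (tetrabenzyl plicatic acid). Hydrogenolysis under the conditions of step 13 returns to 21.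

Step 9. Condensation with the hindered ketone may be slow, and the strong acid may cleave the benzyl ether, epimerise the carbon next to the ketone or leave an unfavourable spiro mixture. The fallback sets out from 13 and comes back at 15. Acetone, TFAA and TFA at 0 °C, routine for an unhindered ketone, would give benzyl 5-(benzyloxy)-2,2-dimethyl-4-oxo-4H-1,3-dioxine-6-carboxylate F7. Heating F7 with 14 in toluene at 110 °C should release acetone by retro-[4+2] and form the acylketene benzyl 3-(benzyloxy)-2,4-dioxobut-3-enoate F8, which menthone traps in a hetero-Diels–Alder reaction under neutral conditions; 15 is then separated from its spiro epimer.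

Step 11. Ionisation of the acylal may compete with that of the benzylic alcohol and lead to reductive opening of the acetal, and the aryl benzyl ethers may suffer in the acid. The fallback sets out from 17 and comes back at 18. 1,1′-Thiocarbonyldiimidazole and DMAP would convert the C4 alcohol into the O-(imidazol-1-ylthiocarbonyl) derivative F9, and Bu3SnH/AIBN in toluene at 80 °C (Barton–McCombie deoxygenation through the benzylic C4 radical) would give 18 without acid; 18 is then hydrolysed as in the second stage of step 11.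

Further compounds
F1 | step 10 | benzyl 4-[4-(benzyloxy)-3-methoxyphenyl]-3-oxobutanoate | COc1cc(CC(=O)CC(=O)OCc2ccccc2)ccc1OCc1ccccc1
F2 | step 10 | benzyl 2-{[3,4-bis(benzyloxy)-5-methoxyphenyl]methylidene}-4-[4-(benzyloxy)-3-methoxyphenyl]-3-oxobutanoate (E/Z mixture) | COc1cc(C=C(C(=O)OCc2ccccc2)C(=O)Cc2ccc(OCc3ccccc3)c(OC)c2)cc(OCc2ccccc2)c1OCc1ccccc1
F3 | step 10 | benzyl (2S,3S)-3-[3,4-bis(benzyloxy)-5-methoxyphenyl]-2-{[4-(benzyloxy)-3-methoxyphenyl]acetyl}oxirane-2-carboxylate | COc1cc(cc(OCc2ccccc2)c1OCc1ccccc1)[C@@H]1O[C@]1(C(=O)OCc1ccccc1)C(=O)Cc1ccc(OCc2ccccc2)c(OC)c1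
F4 | step 10 | benzyl (1S,2S)-7-(benzyloxy)-1-[3,4-bis(benzyloxy)-5-methoxyphenyl]-2-hydroxy-6-methoxy-3-oxo-1,2,3,4-tetrahydronaphthalene-2-carboxylate | COc1cc2c(cc1OCc1ccccc1)[C@H](c1cc(OC)c(OCc3ccccc3)c(OCc3ccccc3)c1)[C@@](O)(C(=O)OCc1ccccc1)C(=O)C2
F5 | step 10 | benzyl (1S,2S)-7-(benzyloxy)-1-[3,4-bis(benzyloxy)-5-methoxyphenyl]-2-hydroxy-6-methoxy-3-methylidene-1,2,3,4-tetrahydronaphthalene-2-carboxylate | COc1cc2c(cc1OCc1ccccc1)[C@H](c1cc(OC)c(OCc3ccccc3)c(OCc3ccccc3)c1)[C@@](O)(C(=O)OCc1ccccc1)C(=C)C2
F6 | step 10 | benzyl (1S,2S,3R)-7-(benzyloxy)-1-[3,4-bis(benzyloxy)-5-methoxyphenyl]-2,3-dihydroxy-3-(hydroxymethyl)-6-methoxy-1,2,3,4-tetrahydronaphthalene-2-carboxylate | COc1cc2c(cc1OCc1ccccc1)[C@H](c1cc(OC)c(OCc3ccccc3)c(OCc3ccccc3)c1)[C@@](O)(C(=O)OCc1ccccc1)[C@](O)(CO)C2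
F7 | step 9 | benzyl 5-(benzyloxy)-2,2-dimethyl-4-oxo-4H-1,3-dioxine-6-carboxylate | CC1(C)OC(=O)C(OCc2ccccc2)=C(C(=O)OCc2ccccc2)O1
F8 | step 9 | benzyl 3-(benzyloxy)-2,4-dioxobut-3-enoate (acylketene) | O=C=C(OCc1ccccc1)C(=O)C(=O)OCc1ccccc1
F9 | step 11 | C4 O-(1H-imidazol-1-ylthiocarbonyl) derivative of 17 | COc1cc2c(cc1OCc1ccccc1)[C@H](c1cc(OC)c(OCc3ccccc3)c(OCc3ccccc3)c1)[C@@]3(C(=O)OCc4ccccc4)[C@](OCc4ccccc4)(C(=O)O[C@@]4(C[C@H](C)CC[C@H]4C(C)C)O3)[C@@H]2OC(=S)n1ccnc1
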